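Time in the vessel comes first here: I mix substrate, coupling partner and protic impurity, isothermally, and want target out of one of these set-ups.

| flask | substrate | coupling partner | protic impurity | remark | time |
|---|---|---|---|---|---|
| winter | 0.10 M | 1.2 equiv | 0.020 M | run made earlier |  |
| noon | 0.067 M | 1.2 equiv | 0.020 M | run made earlier |  |
| dawn | 0.15 M | 1.2 equiv | 0.020 M | run made earlier |  |
| Sunday's | 0.10 M | 1.20 equiv | 0.0200 M | one stirred flow tank at steady state, fed with the mixture as stated, mean residence time 120 min |  |
| Wednesday's | 0.10 M | 1.20 equiv | 0.0200 M | one stirred flow tank at steady state, fed with the mixture as stated, mean residence time 12 min |  |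
| Tuesday's | 0.10 M (fed, over 12.0 min) | 1.20 equiv | 0.0200 M | a stirred flask in which substrate is dosed at a steady rate over 12.0 min without added volume, worked up at 12 min | 12 min |
| Saturday's | 0.10 M | 1.20 equiv | 0.0200 M | a closed flask charged with all of it at once and left for 12 min | 12 min |

| run | time / min | target / % | substrate / % |
|---|---|---|---|
| winter | 1.00 | 1.1 | 99.9 |
| winter | 2.00 | 0.3 | 100.5 |
| winter | 3.00 | 1.4 | 99.3 |
| winter | 4.00 | 0.9 | 99.7 |
| winter | 5.00 | 0.6 | 99.1 |
| winter | 6.00 | 0.5 | 99.5 |
| winter | 8.00 | 0.5 | 99.1 |
| noon | 1.00 | 0.2 | 99.8 |
| noon | 1.33 | 0 | 100.2 |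
| noon | 2.00 | 0.2 | 99.7 |
| noon | 3.00 | 0.1 | 100.1 |
| noon | 5.00 | 0 | 99.6 |
| noon | 8.00 | 0.1 | 100.3 |
| noon | 12.0 | 0 | 98.9 |
| dawn | 1.50 | 0 | 99.2 |
| dawn | 3.00 | 0.5 | 100.4 |
| dawn | 5.00 | 1.2 | 98.6 |
| dawn | 6.00 | 1.3 | 99.0 |
| dawn | 8.00 | 3.1 | 96.3 |
| dawn | 10.0 | 3.4 | 95.0 |
| dawn | 12.0 | 4.7 | 92.0 |

(each reading ± 0.5 percentage points)

- the stated concentrations are those of everything mixed, before any reaction; amounts are the same in each set-up
- the feed brings no volume worth counting
- the earlier runs were made in a closed, stirred flask

1. the set-up with the highest amount of target at the outlet or at the end, in percent of the substrate put in ("none" if the first two lie within 2 percentage points) (Sunday's / Wednesday's / Tuesday's / Saturday's / none)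
2. amount of target at the outlet or at the end, in percent of the substrate put in, Sunday's
3. amount of target at the outlet or at the end, in percent of the substrate put in, Wednesday's
4. amount of target at the outlet or at the end, in percent of the substrate put in, Tuesday's
5. amount of target at the outlet or at the end, in percent of the substrate put in, Saturday's

The runs seem to quarrel. At 12.0 min dawn, charged at 0.15 M, reads 4.7% target, but at 12.0 min noon, charged at 0.067 M, reads 0%. A plain bimolecular coupling makes percent yield proportional to concentration, so noon ought to read 2.10%, with a scatter of 0.5 percentage points.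

Dawn's own curve clears this up. Target climbs from 1.2% at 5.00 min to 4.7% at 12.0 min while substrate still reads 92.0%. I take that as target feeding its own formation (autocatalysis) and freeze substrate and coupling partner at their charge, so target multiplies at a steady rate, which these two readings put at 0.195 min⁻¹. I take that rate to go with the product of the two concentrations, so across 12.0 min it multiplies dawn's target 10.4-fold and noon's 1.59-fold.

At 0.10 M the rate is 0.0867 min⁻¹. This growth constant is the fraction of itself that target adds per minute with substrate and coupling partner frozen. The outflow of a stirred tank removes one part of its target per residence time, so I multiply the two into a growth number, and the balance tips where it passes one. Wednesday's number is 1.04, and Sunday's is 10.4, far above Wednesday's. Wednesday's sits about at one, given two scattered readings behind it, but Sunday's stands well above one, where target should grow until falling substrate and coupling partner pull the number back, so I commit to Sunday's.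

The forecast names Sunday's, with 30% (15% to 75%) for Sunday's, 2.5% for Wednesday's, 0.4% for Tuesday's and 2% for Saturday's. Its ground for Sunday's: “the long residence clears the impurity”.

The set-ups give 18.1% on Sunday's, 2.08% on Wednesday's, 0.318% on Tuesday's and 0.897% on Saturday's, so Sunday's leads.

    substrate + coupling partner + target → 2 target (k = 0.320 M⁻² s⁻¹)
    substrate + coupling partner → target (k = 1.20 × 10⁻⁴ M⁻¹ s⁻¹)
    2 coupling partner → homo dimer (k = 0.00230 M⁻¹ s⁻¹)
    coupling partner + protic impurity → quenched reagent (k = 0.0870 M⁻¹ s⁻¹)
    target ⇌ isomer of the product (K = 2.10, k = 0.00290 s⁻¹)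

Sunday's tank runs the self-feeding step with coupling partner at 0.0261 M and substrate near 0.0474 M, so its growth number, on the constant read from dawn, comes to 1.07, while 34.5% of isomer of the product stands beside target, which is 12 points under the forecast's 30%. Wednesday's tank holds coupling partner at 0.0786 M and substrate at 0.0957 M, so its growth number is 0.653, with 2.18% of isomer of the product beside 2.08% of target.

The numbers in the tables were computed for an exercise; noise was put on by code.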